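# Caraganin C by Baeyer–Villiger ring expansion of a 3-styrylindanone

## Analysis of the target

Caraganin C is a 2,3,4-trisubstituted chroman. Ring A (the benzo ring, methoxy at C7) is fused to the pyran ring O1–C2–C3–C4–C4a–C8a, which carries a 2,4-dimethoxyphenyl group at C2, a 4-hydroxybenzyl group at C3 and an (E)-4-hydroxystyryl group at C4. The three contiguous stereocentres are all R. Read from the SMILES, the C2 aryl and the C4 styryl lie on one face and the C3 benzyl on the other (2,3-trans, 3,4-trans), so all three groups can be equatorial on the half-chair and this is the thermodynamically preferred diastereomer.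

The sensitive groups are:
- two free phenols;
- an electron-rich 1,2-disubstituted styrene, which is easily epoxidised, protonated or hydrogenated;
- the C2–O1 benzylic ether, which the 2,4-dimethoxyphenyl group makes ionisable in acid;
- a C4–H bond that is both benzylic and allylic.

Three aryl methyl ethers must survive, so the phenols need a protecting group that leaves without Lewis-acid demethylation or hydrogenolysis. The hard part is C4: no neighbouring group can dictate its absolute configuration, so a catalyst must set it, and C3 and C2 must then be relayed from it. In addition, the aryl–O1 bond has to be formed at the ring A carbon that is meta to the methoxy group.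

The strategy rests on one feature. If O1 is deleted and C8a is joined directly to C2, the atoms C8a, C4a, C4, C3 and C2 form the five-membered ring of a 1-indanone with its carbonyl at C2. The O1–C8a bond can therefore come from inserting oxygen into the aryl–carbonyl bond of a 6-methoxy-3-styrylindan-1-one. The lactone carbonyl that results is C2 at the oxidation level needed for alkylation at C3 and arylation at C2.

## Retrosynthetic reasoning

**O–Si bonds of 20.** The phenols of target 21 are the only groups that cannot pass through enolate and aryllithium chemistry, so 21 is traced to its bis(triisopropylsilyl) ether 20. Cleavage by fluoride leaves the methyl ethers, the alkene and the acid-labile C2 ether alone.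

**C2–H and O1–C2 bonds of 20.** C2 is flanked by O1 and a strongly donating aryl ring, so a cation at C2 is the most accessible reactive intermediate in the molecule. Cutting C2–H leads to the ring tautomer 19 and from there to the open keto-phenol 18. The forward step closes the phenol onto the ketone and delivers hydride to the cyclic cation; the existing C3 and C4 groups must steer that hydride. No separate stereocontrol element is needed for C2, and the wanted isomer is also the thermodynamic one.

**C2–aryl bond of 18.** With C2 at the carboxyl level, the dimethoxyphenyl ring is removed as aryllithium 17, made from bromide 16. This leaves lactone 15. The cut is made here because the aryl ester of 15 is a strong acylating agent whose leaving group is the ring A phenoxide, which is the O1 needed for the later ring closure.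

**C3–CH2 bond of 15.** The benzyl group is removed as bromide 7, leaving lactone 13, which reacts through its enolate 14. The forward alkylation must go trans to the C4 styryl group. The benzyl group is added after the ring expansion, not before, so that in the key step the aryl carbon competes for migration only against an unsubstituted methylene.

**O1–C8a bond of 13 (key disconnection).** Removing O1 contracts the lactone to indanone 11; in the forward sense a peroxide adds to the ketone to give adduct 12 and the aryl carbon migrates to oxygen. This is the place to cut because it turns an aryl ether synthesis next to a stereocentre into a carbon–carbon bond formation on a cyclopentenone-type acceptor, for which catalytic asymmetric methods are well developed. The C4a–C4 bond and the ring A substitution pattern are then already present in a cheap carbocycle.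

**C4–vinyl bond of 11.** The styryl group is disconnected as alkenylboronate 5 from the β-carbon of indenone 10. The forward reaction is a conjugate addition in which a chiral rhodium catalyst chooses the enone face and so sets C4.

**Fragments.** Indenone 10 comes from commercial indanone 8 by dehydrogenation through bromide 9. Boronate 5 comes from aldehyde 2 and diboronate 3 through its lithio derivative 4. Bromide 7 comes from alcohol 6 and hence also from aldehyde 2. Both oxygenated aryl fragments therefore derive from one protected aldehyde, itself made from 1.

## Alternatives that were turned down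

**Alternative 1:** Desymmetrising Prins cyclisation.
- Disconnection: O1–C2 and C2–C3 are cut together. The C3 benzyl and C4 styryl groups are traced to the two identical arms of the achiral bis-styryl phenol A2; aldehyde A3 supplies C2 and its aryl ring.
- Forward key step: under a chiral acid, A2 and A3 condense to an aryloxycarbenium ion. One of the two enantiotopic arms attacks it through its ring-proximal alkene carbon and closes the pyran ring. The benzylic cation is discharged by loss of the phenolic proton, giving p-quinone methide A1, and a 1,6-hydride reduction would then give 21.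
- For: on step economy and convergency this is clearly stronger than the chosen route. One step makes the ring, two bonds and all three stereocentres, possibly without protecting groups. A chair-like transition state with equatorial groups leads to the all-trans arrangement.
- Against: the absolute configuration depends on a catalyst that is only ion-paired to the electrophile yet must distinguish both the two arms and the two faces in the same event. A2 is a skipped diene with a doubly allylic, benzylic C–H bond, so acid should isomerise or ionise it. A phenol is a poor partner for carbenium ion formation with an aldehyde, and A3 can instead attack the electron-rich ring A. A1 is an electrophile formed in the presence of free phenols and should oligomerise.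
- Comparison: the chosen strategy is several steps longer. In exchange each stereocentre is set in a separate step of a known type, C4 by a ligand and C3 and C2 by the substrate, and nothing more electrophilic than a lactone has to be handled.

**Alternative 2:** Oxa-Povarov annulation.
- Disconnection: C2–C3 and C4–C4a, giving mixed acetal A5 (ring A phenol and the C2 aldehyde already joined) and diene A6.
- Forward key step: a Lewis acid ionises A5. The benzyl-bearing terminus of A6 attacks the aryloxycarbenium ion, and ring A then closes on the aryl-stabilised allyl cation at the carbon para to its methoxy group. The product A4 is one desilylation from 21.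
- For: it is the shortest of all the routes and ends at the penultimate stage. The diene regiochemistry is favourable, and a stepwise cationic pathway tends toward the all-equatorial diastereomer.
- Against: nothing binds a chiral controller to either partner, so a single enantiomer would depend on counter-anion control of the first C–C bond formation. The Friedel–Crafts closure must pick one of several activated positions of ring A. A6 has a doubly activated methylene and can slip into full conjugation or polymerise. A5, with its dimethoxyphenyl group, is very labile.
- Comparison: this alternative wins on step count and loses on the point that matters most, enantiocontrol, and also on regiochemical certainty. The chosen strategy has the C4a–C4 bond in the starting indanone 8 and sets C4 with established rhodium catalysis.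

**Alternative 3:** Iminium Friedel–Crafts and lactolisation as a (3+3) annulation.
- Disconnection: C4–C4a and O1–C2, giving phenol A8 and dienal A9.
- Forward key step: a chiral secondary amine converts A9 into an iminium ion. The carbon of A8 ortho to its hydroxyl attacks the β-carbon, and the phenol oxygen closes onto the liberated aldehyde to give lactol A7. Oxidation would give lactone A10, the tert-butyldimethylsilyl analogue of 13, after which the endgame would be the same.
- For: it reaches the lactone stage about two steps sooner than the chosen route. The styrene never meets a peroxide, and C4 is set by a covalently bound catalyst. On step economy and mildness it is as good or better.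
- Against: A8 is only a mono-methoxy phenol, far less nucleophilic than the naphthols and doubly donor-substituted phenols this chemistry relies on. It offers three ring carbons and the oxygen as nucleophilic sites, and A9 offers both β- and δ-positions. The regiochemistry of both partners is therefore open.
- Comparison: the chosen strategy pays two extra steps. In return the arene connectivity is fixed before any stereocentre is made, and the acceptor has a single electrophilic carbon. Its own risk sits in one step, the chemoselective oxygen insertion.

Key step: step 7

Remarks on the chemistry: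
- Both phenols are carried as triisopropylsilyl ethers. Smaller aryl silyl ethers are at risk in the aqueous base of step 6.
- The aryllithium adduct of step 9 is formulated as the open keto-phenol 18, since phenols form hemiketals with aryl ketones reluctantly. Its ring tautomer 19 is numbered separately and appears only as an intermediate of step 10.

## Route

Step 1
Reactants: 1 4-hydroxybenzaldehyde
Product: 2 4-(triisopropylsilyloxy)benzaldehyde
Conditions: i-Pr3SiCl, imidazole, DMF, rt
Reagents that add atoms: triisopropylsilyl chloride, CC(C)[Si](Cl)(C(C)C)C(C)C
Why: Standard phenol silylation; the bulky silyl ether is chosen because it has to survive aqueous base (step 6), Lewis acids (steps 7 and 10) and organolithium reagents, yet leaves with fluoride without touching the methyl ethers.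

Step 2
Reactants: 2 4-(triisopropylsilyloxy)benzaldehyde; 3 bis(pinacolato)borylmethane [2,2'-methylenebis(4,4,5,5-tetramethyl-1,3,2-dioxaborolane)]
Product: 5 (E)-4,4,5,5-tetramethyl-2-{2-[4-(triisopropylsilyloxy)phenyl]ethenyl}-1,3,2-dioxaborolane, via lithiated diboronate 4 (not isolated)
Conditions: 3, lithium 2,2,6,6-tetramethylpiperidide (from the amine and n-BuLi), THF, 0 °C; then 2, −78 °C → rt; H2O
Reagents that add atoms: none
Why: Boron–Wittig olefination: the diboryl carbanion 4 adds to the aldehyde and the adduct loses a boron–oxygen unit by syn elimination, which with aldehydes should give the (E)-alkenylboronate; the hindered amide base deprotonates 3 without attacking boron.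

Step 3
Reactants: 2 4-(triisopropylsilyloxy)benzaldehyde
Product: 6 [4-(triisopropylsilyloxy)phenyl]methanol
Conditions: NaBH4, MeOH/THF, 0 °C
Reagents that add atoms: none
Why: Borohydride reduction of an aromatic aldehyde; the hindered aryl silyl ether should not be cleaved by the alkoxide present at 0 °C.

Step 4
Reactants: 6 [4-(triisopropylsilyloxy)phenyl]methanol
Product: 7 4-(triisopropylsilyloxy)benzyl bromide
Conditions: CBr4, PPh3, CH2Cl2, 0 °C
Reagents that add atoms: carbon tetrabromide, BrC(Br)(Br)Br
Why: Appel bromination under neutral conditions, which avoids the HBr that would threaten the silyl ether; the bromide is used without storage because p-oxygenated benzyl bromides ionise easily.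

Step 5
Reactants: 8 6-methoxy-1-indanone
Product: 10 6-methoxy-1H-inden-1-one, via 3-bromo-6-methoxyindan-1-one 9 (not isolated)
Conditions: NBS, AIBN (cat.), CCl4, reflux; then Et3N, 0 °C; kept in solution and used at once
Reagents that add atoms: none
Why: Wohl–Ziegler bromination selects the C3–H bond, which is benzylic and para to the methoxy group, and base-induced loss of HBr from the β-bromo ketone 9 gives the enone; the indenone is not concentrated because indenones oligomerise when neat.

Step 6
Reactants: 10 6-methoxy-1H-inden-1-one; 5 (E)-4,4,5,5-tetramethyl-2-{2-[4-(triisopropylsilyloxy)phenyl]ethenyl}-1,3,2-dioxaborolane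
Product: 11 (S)-6-methoxy-3-[(E)-4-(triisopropylsilyloxy)styryl]indan-1-one
Conditions: [RhCl(C2H4)2]2 (cat.), (S)-BINAP, aq. K3PO4, 1,4-dioxane, 30 °C, slow addition of 10
Reagents that add atoms: none
Why: Hayashi–Miyaura asymmetric conjugate addition: boron-to-rhodium transmetalation gives a styryl–rhodium species that inserts the C2=C3 bond of the indenone, and water protonates the resulting rhodium enolate; the bisphosphine selects the enone face and so sets the stereocentre, and (S)-BINAP is assigned by analogy with 2-cyclopentenone, whose (S)-3-substituted adducts have the same spatial arrangement as (S)-11 (the mirror-image ligand would be used if the benzo ring reversed the sense).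

Step 7
Reactants: 11 (S)-6-methoxy-3-[(E)-4-(triisopropylsilyloxy)styryl]indan-1-one
Product: 13 (S)-7-methoxy-4-[(E)-4-(triisopropylsilyloxy)styryl]chroman-2-one, via Criegee adduct 12 (not isolated)
Conditions: Me3SiOOSiMe3, SnCl4, trans-cyclohexane-1,2-diamine, 4 Å MS, CH2Cl2, −20 → 0 °C
Reagents that add atoms: bis(trimethylsilyl) peroxide, C[Si](C)(C)OO[Si](C)(C)C
Why: Baeyer–Villiger oxidation: the amine-tempered tin Lewis acid activates the C1 carbonyl, the silyl peroxide adds to give the silyl perketal 12, and the C1–C7a bond, held anti to the O–O bond, shifts to the proximal oxygen as the silanolate leaves, which forms O1–C8a and, after silyl transfer, the lactone carbonyl and hexamethyldisiloxane. The closest known reactions are the oxidation of 1-indanones to 3,4-dihydrocoumarins and the Lewis-acid-promoted silyl peroxide oxidation of ketones that contain alkenes. The six-membered lactone ring arises by a 1,2-shift that expands the five-membered ketone ring, so it is an insertion and not an exo or endo cyclisation. No stereocentre is created; the existing one (indanone C3, chroman C4) is neither the migrating carbon nor enolisable and should pass through unchanged. The first selectivity needed is aryl over alkyl migration, secured because the only competitor is the unsubstituted C2 methylene, the poorest migrating group, while the sp2 aryl carbon stabilises the electron-deficient transition state better. The methoxy group is meta to the migrating carbon and gives no extra help, but for the same reason it is not conjugated to the carbonyl and does not lower its electrophilicity. The second selectivity is ketone over alkene, secured by the reagent: a silyl peroxide reacts as a nucleophile at an activated carbonyl and has no electrophilic peracid oxygen for the styrene. The low temperature and the moderated Lewis acid are meant to keep the styrene from cationic oligomerisation and to preserve the aryl silyl ether.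

Step 8
Reactants: 13 (S)-7-methoxy-4-[(E)-4-(triisopropylsilyloxy)styryl]chroman-2-one; 7 4-(triisopropylsilyloxy)benzyl bromide
Product: 15 (3R,4R)-7-methoxy-3-[4-(triisopropylsilyloxy)benzyl]-4-[(E)-4-(triisopropylsilyloxy)styryl]chroman-2-one, via lithium enolate 14 (not isolated)
Conditions: LiN(SiMe3)2, THF, −78 °C; then 7, −78 → −40 °C
Reagents that add atoms: none
Why: Alkylation of a lactone enolate: in 14 the C4 styryl group sits pseudo-axial, away from the peri C5–H, and shields one face, so the benzylic bromide should enter at C3 from the opposite face and give the 3,4-trans lactone; the low temperature suppresses ketene formation and self-acylation of the aryl ester enolate.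

Step 9
Reactants: 15 (3R,4R)-7-methoxy-3-[4-(triisopropylsilyloxy)benzyl]-4-[(E)-4-(triisopropylsilyloxy)styryl]chroman-2-one; 16 1-bromo-2,4-dimethoxybenzene
Product: 18 (2R,3R,E)-1-(2,4-dimethoxyphenyl)-3-(2-hydroxy-4-methoxyphenyl)-2-[4-(triisopropylsilyloxy)benzyl]-5-[4-(triisopropylsilyloxy)phenyl]pent-4-en-1-one, via 2,4-dimethoxyphenyllithium 17 (not isolated)
Conditions: 16, n-BuLi, THF, −78 °C; added slowly to 15, THF, −78 °C; AcOH quench at −78 °C
Reagents that add atoms: none
Why: Bromine–lithium exchange followed by acyl substitution on the aryl ester: the tetrahedral adduct expels the ring A phenoxide, and the ketone released is α-branched and deactivated by two methoxy donors, so it should resist a second addition while the aryllithium is kept the limiting species; the cold acidic quench protects the C3 stereocentre from enolisation.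

Step 10
Reactants: 18 (2R,3R,E)-1-(2,4-dimethoxyphenyl)-3-(2-hydroxy-4-methoxyphenyl)-2-[4-(triisopropylsilyloxy)benzyl]-5-[4-(triisopropylsilyloxy)phenyl]pent-4-en-1-one
Product: 20 (2R,3R,4R)-2-(2,4-dimethoxyphenyl)-7-methoxy-3-[4-(triisopropylsilyloxy)benzyl]-4-[(E)-4-(triisopropylsilyloxy)styryl]chroman, via ring-closed lactol 19 (not isolated)
Conditions: Et3SiH, BF3·OEt2, CH2Cl2, −78 → −30 °C
Reagents that add atoms: none
Why: Reductive cyclisation by ionic hydrogenation: the Lewis acid drives the phenol onto the ketone, lactol 19 ionises to a 2-aryl-chromenylium ion stabilised by O1 and the dimethoxyphenyl ring, and the silane delivers hydride axially to the half-chair that has the C3 and C4 groups pseudo-equatorial, on the face away from the C4 styryl group, so the aryl group ends equatorial and trans to the C3 benzyl group (2R); reversible ionisation at C2 would lead to the same all-equatorial isomer.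

Step 11
Reactants: 20 (2R,3R,4R)-2-(2,4-dimethoxyphenyl)-7-methoxy-3-[4-(triisopropylsilyloxy)benzyl]-4-[(E)-4-(triisopropylsilyloxy)styryl]chroman
Product: 21 caraganin C, (2R,3R,4R)-2-(2,4-dimethoxyphenyl)-3-(4-hydroxybenzyl)-4-[(E)-4-hydroxystyryl]-7-methoxychroman
Conditions: Bu4NF, AcOH, THF, 0 °C
Reagents that add atoms: none
Why: Fluoride cleavage of both aryl silyl ethers; acetic acid buffers the phenoxides, and the methyl ethers, the alkene and the acid-sensitive C2 ether should be untouched.

## Compound list

1 | 4-hydroxybenzaldehyde | O=Cc1ccc(O)cc1 | starting material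
2 | 4-(triisopropylsilyloxy)benzaldehyde | O=Cc1ccc(O[Si](C(C)C)(C(C)C)C(C)C)cc1 | intermediate
3 | bis(pinacolato)borylmethane | CC1(C)OB(CB2OC(C)(C)C(C)(C)O2)OC1(C)C | starting material
4 | lithio-bis(pinacolatoboryl)methane (lithiated diboronate) | [Li]C(B1OC(C)(C)C(C)(C)O1)B1OC(C)(C)C(C)(C)O1 | intermediate
5 | (E)-4,4,5,5-tetramethyl-2-{2-[4-(triisopropylsilyloxy)phenyl]ethenyl}-1,3,2-dioxaborolane | CC1(C)OB(/C=C/c2ccc(O[Si](C(C)C)(C(C)C)C(C)C)cc2)OC1(C)C | intermediate
6 | [4-(triisopropylsilyloxy)phenyl]methanol | OCc1ccc(O[Si](C(C)C)(C(C)C)C(C)C)cc1 | intermediate
7 | 4-(triisopropylsilyloxy)benzyl bromide | BrCc1ccc(O[Si](C(C)C)(C(C)C)C(C)C)cc1 | intermediate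
8 | 6-methoxy-1-indanone | COc1ccc2c(c1)C(=O)CC2 | starting material
9 | 3-bromo-6-methoxyindan-1-one (racemic) | COc1ccc2c(c1)C(=O)CC2Br | intermediate
10 | 6-methoxy-1H-inden-1-one | COc1ccc2c(c1)C(=O)C=C2 | intermediate
11 | (S)-6-methoxy-3-[(E)-4-(triisopropylsilyloxy)styryl]indan-1-one | COc1ccc2c(c1)C(=O)C[C@H]2/C=C/c1ccc(O[Si](C(C)C)(C(C)C)C(C)C)cc1 | intermediate
12 | (3S)-6-methoxy-3-[(E)-4-(triisopropylsilyloxy)styryl]-1-(trimethylsilyloxy)-1-(trimethylsilylperoxy)indane (Criegee adduct, mixture at C1) | COc1ccc2c(c1)C(O[Si](C)(C)C)(OO[Si](C)(C)C)C[C@H]2/C=C/c1ccc(O[Si](C(C)C)(C(C)C)C(C)C)cc1 | intermediate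
13 | (S)-7-methoxy-4-[(E)-4-(triisopropylsilyloxy)styryl]chroman-2-one | COc1ccc2c(c1)OC(=O)C[C@H]2/C=C/c1ccc(O[Si](C(C)C)(C(C)C)C(C)C)cc1 | intermediate
14 | lithium enolate of 13 | COc1ccc2c(c1)OC(O[Li])=C[C@H]2/C=C/c1ccc(O[Si](C(C)C)(C(C)C)C(C)C)cc1 | intermediate
15 | (3R,4R)-7-methoxy-3-[4-(triisopropylsilyloxy)benzyl]-4-[(E)-4-(triisopropylsilyloxy)styryl]chroman-2-one | COc1ccc2c(c1)OC(=O)[C@H](Cc1ccc(O[Si](C(C)C)(C(C)C)C(C)C)cc1)[C@H]2/C=C/c1ccc(O[Si](C(C)C)(C(C)C)C(C)C)cc1 | intermediate
16 | 1-bromo-2,4-dimethoxybenzene | COc1ccc(Br)c(OC)c1 | starting material
17 | 2,4-dimethoxyphenyllithium | [Li]c1ccc(OC)cc1OC | intermediate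
18 | (2R,3R,E)-1-(2,4-dimethoxyphenyl)-3-(2-hydroxy-4-methoxyphenyl)-2-[4-(triisopropylsilyloxy)benzyl]-5-[4-(triisopropylsilyloxy)phenyl]pent-4-en-1-one | COc1ccc(c(O)c1)[C@H](/C=C/c1ccc(O[Si](C(C)C)(C(C)C)C(C)C)cc1)[C@@H](Cc1ccc(O[Si](C(C)C)(C(C)C)C(C)C)cc1)C(=O)c1ccc(OC)cc1OC | intermediate
19 | (3R,4R)-2-(2,4-dimethoxyphenyl)-7-methoxy-3-[4-(triisopropylsilyloxy)benzyl]-4-[(E)-4-(triisopropylsilyloxy)styryl]chroman-2-ol (mixture at C2) | COc1ccc2c(c1)OC(O)(c1ccc(OC)cc1OC)[C@H](Cc1ccc(O[Si](C(C)C)(C(C)C)C(C)C)cc1)[C@H]2/C=C/c1ccc(O[Si](C(C)C)(C(C)C)C(C)C)cc1 | intermediate
20 | (2R,3R,4R)-2-(2,4-dimethoxyphenyl)-7-methoxy-3-[4-(triisopropylsilyloxy)benzyl]-4-[(E)-4-(triisopropylsilyloxy)styryl]chroman | COc1ccc2c(c1)O[C@@H](c1ccc(OC)cc1OC)[C@H](Cc1ccc(O[Si](C(C)C)(C(C)C)C(C)C)cc1)[C@H]2/C=C/c1ccc(O[Si](C(C)C)(C(C)C)C(C)C)cc1 | intermediate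
21 | caraganin C, (2R,3R,4R)-2-(2,4-dimethoxyphenyl)-3-(4-hydroxybenzyl)-4-[(E)-4-hydroxystyryl]-7-methoxychroman | COc1ccc2c(c1)O[C@@H](c1ccc(OC)cc1OC)[C@H](Cc1ccc(O)cc1)[C@H]2/C=C/c1ccc(O)cc1 | target

## Step count and least certain steps

Total step count: 11. Longest linear sequence: 8 steps (steps 1, 2, 6, 7, 8, 9, 10, 11, from 4-hydroxybenzaldehyde through boronate 5). The other branches are shorter: step 5 from indanone 8 joins at step 6, and steps 3 and 4 join at step 8.

**Step 7 (key step).** The conjugated aryl ketone may add the silyl peroxide slowly. Forcing the reaction with more Lewis acid or a higher temperature invites Lewis-acid-initiated oligomerisation or oxidative attack of the electron-rich styrene and ring A. A second failure mode is partial migration of the C2 methylene, because the methoxy group is meta to the migrating carbon and gives it no assistance.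

Fallback: set out from boronate 5 and add it, under rhodium catalysis with a chiral bisphosphine, to commercial 7-methoxycoumarin F1. This is an asymmetric conjugate addition to a coumarin and gives lactone 13 directly, with C4 set by the ligand, so the route rejoins at 13. The lactone ring is then bought instead of made by ring expansion. The coumarin is a weaker acceptor than the indenone, which is why this is the reserve and not the route.

**Step 6.** Base-initiated self-addition and oligomerisation of indenone 10 may outrun carbometalation. Enantioselectivity may erode through a ligand-free rhodium pathway, and the benzo ring may reverse or weaken the facial preference inferred from cyclopentenone.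

Fallback: set out from aldehyde 2 and avoid the indenone altogether.
- Wittig homologation of 2 with (triphenylphosphoranylidene)acetaldehyde gives (E)-3-[4-(triisopropylsilyloxy)phenyl]prop-2-enal F2.
- Claisen–Schmidt condensation of F2 with commercial 1-(2-bromo-5-methoxyphenyl)ethan-1-one F3 (Ba(OH)2, EtOH) gives the dienone (2E,4E)-1-(2-bromo-5-methoxyphenyl)-5-[4-(triisopropylsilyloxy)phenyl]penta-2,4-dien-1-one F4.
- Miyaura borylation of F4 (bis(pinacolato)diboron, Pd(dppf)Cl2, KOAc) gives the arylboronate (2E,4E)-1-[5-methoxy-2-(4,4,5,5-tetramethyl-1,3,2-dioxaborolan-2-yl)phenyl]-5-[4-(triisopropylsilyloxy)phenyl]penta-2,4-dien-1-one F5.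
- Rhodium-catalysed asymmetric intramolecular 1,4-addition of the aryl–boron bond of F5 to its own enone, with a chiral phosphorus ligand, closes the five-membered ring and gives indanone 11, where the route is rejoined.

**Step 9.** The tetrahedral adduct of an aryl ester collapses even at −78 °C, so a second aryllithium addition to the liberated ketone is possible. The aryllithium may also act as a base at C3, on lactone 15 or on the ketone, with loss of the C3 configuration.

Fallback: set out from lactone 15. Opening it with N,O-dimethylhydroxylamine hydrochloride and i-PrMgCl gives the phenolic Weinreb amide (2R,3R,E)-3-(2-hydroxy-4-methoxyphenyl)-N-methoxy-N-methyl-2-[4-(triisopropylsilyloxy)benzyl]-5-[4-(triisopropylsilyloxy)phenyl]pent-4-enamide F6. Treatment with a little over two equivalents of aryllithium 17 (one is consumed by the phenol) gives a chelated adduct that cannot add a second time and releases keto-phenol 18 on work-up, where the route is rejoined.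

**Step 10.** Three processes threaten this step:
- over-reduction, by renewed ionisation of the C2–O1 bond of the product (the dimethoxyphenyl group makes C2 an excellent cation) and a second hydride transfer to the ring-opened diarylalkane;
- protonation and ionic hydrogenation of the styrene by adventitious Brønsted acid;
- epimerisation at C3 through reversible proton loss from the chromenylium ion to the enol ether.

Fallback: set out from keto-phenol 18 and separate hydride from acid. Reduction with NaBH4 gives the benzylic alcohol (2R,3R,E)-1-(2,4-dimethoxyphenyl)-3-(2-hydroxy-4-methoxyphenyl)-2-[4-(triisopropylsilyloxy)benzyl]-5-[4-(triisopropylsilyloxy)phenyl]pent-4-en-1-ol F7 as a mixture at the carbinol carbon. A catalytic amount of a mild acid (pyridinium p-toluenesulfonate, CH2Cl2) then ionises the dimethoxybenzylic alcohol, and the phenol captures the cation under thermodynamic control to give the all-equatorial chroman 20, where the route is rejoined.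

## Further compounds

F1 | step 7 | 7-methoxycoumarin | COc1ccc2ccc(=O)oc2c1
F2 | step 6 | (E)-3-[4-(triisopropylsilyloxy)phenyl]prop-2-enal | O=C/C=C/c1ccc(O[Si](C(C)C)(C(C)C)C(C)C)cc1
F3 | step 6 | 1-(2-bromo-5-methoxyphenyl)ethan-1-one | COc1ccc(Br)c(c1)C(C)=O
F4 | step 6 | (2E,4E)-1-(2-bromo-5-methoxyphenyl)-5-[4-(triisopropylsilyloxy)phenyl]penta-2,4-dien-1-one | COc1ccc(Br)c(c1)C(=O)/C=C/C=C/c1ccc(O[Si](C(C)C)(C(C)C)C(C)C)cc1
F5 | step 6 | (2E,4E)-1-[5-methoxy-2-(4,4,5,5-tetramethyl-1,3,2-dioxaborolan-2-yl)phenyl]-5-[4-(triisopropylsilyloxy)phenyl]penta-2,4-dien-1-one | COc1ccc(B2OC(C)(C)C(C)(C)O2)c(c1)C(=O)/C=C/C=C/c1ccc(O[Si](C(C)C)(C(C)C)C(C)C)cc1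
F6 | step 9 | (2R,3R,E)-3-(2-hydroxy-4-methoxyphenyl)-N-methoxy-N-methyl-2-[4-(triisopropylsilyloxy)benzyl]-5-[4-(triisopropylsilyloxy)phenyl]pent-4-enamide | COc1ccc(c(O)c1)[C@H](/C=C/c1ccc(O[Si](C(C)C)(C(C)C)C(C)C)cc1)[C@@H](Cc1ccc(O[Si](C(C)C)(C(C)C)C(C)C)cc1)C(=O)N(C)OC
F7 | step 10 | (2R,3R,E)-1-(2,4-dimethoxyphenyl)-3-(2-hydroxy-4-methoxyphenyl)-2-[4-(triisopropylsilyloxy)benzyl]-5-[4-(triisopropylsilyloxy)phenyl]pent-4-en-1-ol (mixture at C1) | COc1ccc(c(O)c1)[C@H](/C=C/c1ccc(O[Si](C(C)C)(C(C)C)C(C)C)cc1)[C@@H](Cc1ccc(O[Si](C(C)C)(C(C)C)C(C)C)cc1)C(O)c1ccc(OC)cc1OC
A1 | alternative 1 | (2R,3R,4R)-2-(2,4-dimethoxyphenyl)-4-[(E)-4-hydroxystyryl]-7-methoxy-3-[(4-oxocyclohexa-2,5-dien-1-ylidene)methyl]chroman (p-quinone methide) | COc1ccc2c(c1)O[C@@H](c1ccc(OC)cc1OC)[C@H](C=C1C=CC(=O)C=C1)[C@H]2/C=C/c1ccc(O)cc1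
A2 | alternative 1 | 2-[(1E,4E)-1,5-bis(4-hydroxyphenyl)penta-1,4-dien-3-yl]-5-methoxyphenol | COc1ccc(c(O)c1)C(/C=C/c1ccc(O)cc1)/C=C/c1ccc(O)cc1
A3 | alternative 1 | 2,4-dimethoxybenzaldehyde | COc1ccc(C=O)c(OC)c1
A4 | alternative 2 | (2R,3R,4R)-3-[4-(tert-butyldimethylsilyloxy)benzyl]-4-[(E)-4-(tert-butyldimethylsilyloxy)styryl]-2-(2,4-dimethoxyphenyl)-7-methoxychroman | COc1ccc2c(c1)O[C@@H](c1ccc(OC)cc1OC)[C@H](Cc1ccc(O[Si](C)(C)C(C)(C)C)cc1)[C@H]2/C=C/c1ccc(O[Si](C)(C)C(C)(C)C)cc1
A5 | alternative 2 | 2,4-dimethoxy-1-[methoxy(3-methoxyphenoxy)methyl]benzene (mixed acetal) | COc1cccc(OC(OC)c2ccc(OC)cc2OC)c1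
A6 | alternative 2 | (1E,3E)-1,5-bis[4-(tert-butyldimethylsilyloxy)phenyl]penta-1,3-diene | CC(C)(C)[Si](C)(C)Oc1ccc(C/C=C/C=C/c2ccc(O[Si](C)(C)C(C)(C)C)cc2)cc1
A7 | alternative 3 | (4S)-4-[(E)-4-(tert-butyldimethylsilyloxy)styryl]-7-methoxychroman-2-ol (anomeric mixture) | COc1ccc2c(c1)OC(O)C[C@H]2/C=C/c1ccc(O[Si](C)(C)C(C)(C)C)cc1
A8 | alternative 3 | 3-methoxyphenol | COc1cccc(O)c1
A9 | alternative 3 | (2E,4E)-5-[4-(tert-butyldimethylsilyloxy)phenyl]penta-2,4-dienal | O=C/C=C/C=C/c1ccc(O[Si](C)(C)C(C)(C)C)cc1
A10 | alternative 3 | (S)-4-[(E)-4-(tert-butyldimethylsilyloxy)styryl]-7-methoxychroman-2-one | COc1ccc2c(c1)OC(=O)C[C@H]2/C=C/c1ccc(O[Si](C)(C)C(C)(C)C)cc1
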